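# Proposed synthesis of CNP0225437.1, (3R,4R,5S)-5-acetoxy-3-(6-methylheptanoyloxy)-4-tigloyloxycyclohex-1-ene-1-carboxylic acid (18)

Atom labels C1–C6 and O3–O5 refer to the cyclohexene ring of the target (C1 bears CO2H, C2 is the vinylic CH, C6 is CH2). Plain numbers 1–18 are compounds.

## Analysis of the target

The target 18 is a cyclohex-1-ene-1-carboxylic acid: one carbocycle C1–C6, C1=C2 conjugated with the free CO2H, C6 a methylene, and three contiguous oxygen-bearing stereocentres C3 (allylic), C4 and C5. Each oxygen carries a different acyl group: 6-methylheptanoyl on O3, tigloyl ((E)-2-methylbut-2-enoyl) on O4 and acetyl on O5. The configuration is (3R,4R,5S): O3 and O5 lie on one face and O4 on the other, so the triad is all-trans. Compared with natural (3R,4S,5R)-shikimic acid A1, both C4 and C5 are inverted, so the chiral pool offers only C3. Sensitive points are 1,2-acyl migration whenever a free hydroxyl sits next to an ester under base, the allylic C3 ester (ionisation or elimination leads towards benzoates), the tiglate as a Michael acceptor, and a carboxylic acid that cannot be freed by saponification beside three esters. The difficulty is twofold: a non-natural all-trans triad must be made in one absolute sense, and three secondary oxygens of similar reactivity must be told apart without a long protecting-group sequence. The feature used here is that C2 and C5 are 1,4-related across the ring and that a hydrogen on C1 would be α to the carboxyl: extending the C5–O bond to C2 as a one-atom bridge turns the ring into a 7-oxabicyclo[2.2.1]heptane-2-carboxylate, the Diels–Alder adduct of furan 1 with an acrylic acid derivative. In that bicycle the bridge oxygen is the future O5, β-elimination from C1 re-creates C1=C2, and the only open (exo) face of the alkene fixes the C3–O and C4–O bonds relative to O5.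

## Retrosynthetic reasoning

**18 ⇒ 17.** The acid is unveiled last by cutting the O–CH2Ar bond of a 4-methoxybenzyl ester. Acidolysis leaves the three secondary esters untouched, which hydrolysis of a simple alkyl ester would not.

**17 ⇒ 15 + 16.** The acyl–O4 bond is cut. The tiglate enters last because O4 is the one oxygen that the preceding step sets free as a hydroxyl; no protecting group is needed and the Michael acceptor is exposed to only one further step.

**15 ⇒ 13 + 14.** At C3 the alkyl–oxygen bond is cut, not the acyl–oxygen bond: the acid 14 is the nucleophile and the vinyl epoxide 13 the electrophile. C3 is the allylic carbon of the epoxide, so attack there is favoured, inversion gives the 3,4-trans relation, and O4 emerges as the only free hydroxyl. One step thus forms the C3 ester, sets C3 and distinguishes O3 from O4.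

**13 ⇒ 10 + 11.** At C5 the alkyl–oxygen bond is cut again: acetic acid 11 displaces the activated hydroxyl of 10 with inversion (Mitsunobu). The bicycle can only deliver the epoxide cis to O5 (see the next paragraph); inverting C5 converts this cis arrangement into the required trans one and installs the acetate in the same operation. This is preferred to epoxidising a dienyl acetate anti to the acetate, a facial preference that an acetate controls poorly.

**10 ⇒ 7.** O5 is reconnected to C2: 10 is the product of E1cB opening of the oxygen bridge of 7. The forward step creates C1=C2 in conjugation with the ester and turns the bridge oxygen into the C5 hydroxyl. The epoxide of 7 is exo, hence cis to the bridge oxygen, and this relation is carried into 10.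

**7 ⇒ 4 + 5 (via 6).** The imide needed for two-point binding to the catalyst is exchanged for the ester needed at the end. The exchange is placed after epoxidation so that no alkene, and therefore no cycloreversion, remains in the substrate.

**4 ⇒ 3.** The epoxide oxygen is removed from the exo face of the strained alkene. The rigid bicycle makes this face the only accessible one, so both C–O bonds (future C3–O and C4–O) are set relative to the bridgehead without a reagent-controlled step.

**3 ⇒ 1 + 2.** The bonds C1–C2 and C5–C6 (target numbering) are cut in a Diels–Alder disconnection. Two flat, achiral, commercial compounds give all six ring carbons, the latent O5 and the carboxyl carbon. A chiral Lewis acid sets the bridgehead that becomes C5, and every other stereocentre of 18 is relayed from it.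

## Alternatives that were turned down

**Alternative 1:** the textbook disconnection cuts only the three acyl–oxygen bonds and buys the ring as (−)-shikimic acid A1. Because A1 is (3R,4S,5R), the forward key step is a pair of inversions: after esterification of the carboxyl group, Mitsunobu-type closure of O4 onto C5 gives the hydroxy epoxide methyl ester A2 (C5 inverted), O3 is acylated, and the epoxide must then be opened at C4 by the parent acid of 16. It was turned down on mechanism. In A2, C4 is flanked by two oxygenated carbons and is inductively retarded, and trans-diaxial opening directs nucleophiles to C5, which restores the configuration of A1 and leaves C4 untouched. The C3 oxygen of A2 lies on the same face as the epoxide and cannot deliver a nucleophile to C4. Inverting the two centres separately needs protection of the other hydroxyls each time, which brings the count above ten steps, most of them protecting-group steps, and a methyl ester at C1 could not be removed at the end.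

**Alternative 2:** cut C1=C2 by ring-closing metathesis. The pentose D-arabinose A3 would supply C4 and C3 of the target from its own C2 and C3. After iodination at its primary carbon, A3 is fragmented reductively with zinc and the chain is extended in the same pot by Barbier 2-(ethoxycarbonyl)allylation to give the diene A4, which second-generation Grubbs catalyst closes to the triol ester A5. It was turned down because the key step forms a bond that carries no stereochemical information. C5 is created in the Barbier addition under weak, medium-dependent 1,2-induction from the two centres inherited from A3, and O3 and O4 arrive in A5 as an undifferentiated trans-diol. Telling three hydroxyls apart then requires a protecting-group sequence that makes the route longer than ten steps.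

**Alternative 3:** cut the C4–O alkyl–oxygen bond in a desymmetrisation. The meso epoxide A6 is opened by the parent acid of 16 under a chiral salen complex of trivalent cobalt, (salen)Co(O2CR), to give the hydroxy ester A7, which sets C4 and C5 and distinguishes O4 from O5 in one step. It was turned down because A7 still lacks the carboxyl carbon and O3. Its remaining alkene carbons and the two allylic methylenes differ only through a remote acyl group, so no reagent can choose C1 over C2 for carbon and C3 over C6 for oxygen. At least five further steps of uncontrolled regiochemistry would follow, and carboxylic-acid openings of six-membered meso epoxides such as A6 are only moderately enantioselective.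

Key step: step 1

Assumption: the sense of induction in step 1 is taken from the accepted model for this catalyst class (s-cis acryloyl imide chelated to square-planar divalent copper, the diene adding to the face not covered by a tert-butyl group). On that model the (R,R) ligand gives the (1R,2R,4R) endo adduct; if the opposite sense were found, the (S,S) ligand would be used and nothing else would change. (R,R)-t-Bu-box = 2,2′-(propane-2,2-diyl)bis[(4R)-4-tert-butyl-4,5-dihydro-1,3-oxazole].

## Route

**Step 1**
Reactants: 1 furan; 2 3-acryloyl-1,3-oxazolidin-2-one
Product: 3 3-[(1R,2R,4R)-7-oxabicyclo[2.2.1]hept-5-ene-2-carbonyl]-1,3-oxazolidin-2-one (endo adduct)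
Conditions: 1 (10 equiv), [Cu((R,R)-t-Bu-box)](SbF6)2 (5 mol%, from CuCl2, ligand and AgSbF6), CH2Cl2, −78 °C; cold filtration through silica, crystallisation
Reagents that add atoms: none
Why: Lewis-acid-catalysed normal-demand [4+2] cycloaddition in which 2 chelates the divalent copper centre through both carbonyl oxygens with the acryloyl group s-cis, which lowers its LUMO and fixes its geometry. The closest known reaction type is the bis(oxazoline)–copper-catalysed Diels–Alder reaction of acryloyl oxazolidinones with cyclic dienes, furan included. One suprafacial event forms the σ-bonds C1–C2 and C5–C6 (target numbering) and closes, by concerted cycloaddition, both the carbocycle and the oxygen-bridged rings of the 7-oxabicyclo[2.2.1]heptene. C2 of 3 (lost later) is set by the catalyst, because one tert-butyl group of the ligand covers one face of the bound acryloyl group and furan adds to the other. The bridgeheads C1 and C4 of 3 follow from C2 through the endo transition state, and C4 is the centre that is kept and becomes C5 of the target. The step needs enantiofacial control, endo over exo control (the exo adduct of the same dienophile face has the opposite bridgehead configuration) and kinetic control of a reversible reaction. Two-point binding of the imide, the low temperature and the weakly coordinating counter-ion should secure these, and crystallisation of 3 should remove minor isomers. The precursors are two flat achiral commodity compounds, while the product holds all six ring carbons, the latent O5 and a rigid frame that dictates the face of step 2.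

**Step 2**
Reactants: 3
Product: 4 3-[(1R,2R,4S,5S,6R)-3,8-dioxatricyclo[3.2.1.0^{2,4}]octane-6-carbonyl]-1,3-oxazolidin-2-one (exo epoxide)
Conditions: mCPBA (1.5 equiv), NaHCO3, CH2Cl2, 0 °C → rt
Reagents that add atoms: mCPBA (3-chloroperoxybenzoic acid), OOC(=O)c1cccc(Cl)c1
Why: Prilezhaev epoxidation of the strained alkene; the endo face is closed by the endo acyl group and the two-carbon bridge, so oxygen should be delivered to the exo face only, cis to the bridge oxygen, which fixes the future C3–O and C4–O bonds on the face of the future C5–O bond. Removing the alkene also removes the retro-Diels–Alder pathway.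

**Step 3**
Reactants: 4; 5 4-methoxybenzyl alcohol
Product: 7 4-methoxybenzyl (1R,2R,4S,5S,6R)-3,8-dioxatricyclo[3.2.1.0^{2,4}]octane-6-carboxylate, via lithium 4-methoxybenzyl oxide 6 (not isolated)
Conditions: 5 (1.5 equiv), n-BuLi (1.3 equiv), THF, −78 → 0 °C; then 4, −20 → 0 °C; aq. NH4Cl
Reagents that add atoms: none
Why: alkoxide cleavage of an N-acyl oxazolidinone at the exocyclic carbonyl, the standard way to remove this imide as a benzyl-type ester; it gives an ester that survives steps 4–7 and falls to acid in step 8. Epimerisation at C6 or some premature bridge opening would be harmless, since C6 becomes sp2 and the bridge is opened in step 4.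

**Step 4**
Reactants: 7
Product: 10 4-methoxybenzyl (1S,5R,6R)-5-hydroxy-7-oxabicyclo[4.1.0]hept-2-ene-3-carboxylate (epoxide cis to the hydroxyl), via lithium ester enolate 8 (not isolated), via lithium alkoxide 9 (not isolated)
Conditions: LiN(SiMe3)2 (1.1 equiv), THF, −78 → −30 °C; aq. NH4Cl at −78 °C
Reagents that add atoms: none
Why: E1cB fragmentation typical of 7-oxabicyclo[2.2.1]heptane-2-carboxylates: the enolate 8 expels the bridge oxygen from the β-carbon, which creates the conjugated C1=C2 bond of the target and leaves the oxygen on the other bridgehead as alkoxide 9. No stereocentre is formed; the cis relation of epoxide and hydroxyl is inherited from step 2, and strain release drives the step at low temperature. Because the alkoxide of 9 is cis to the epoxide it cannot reach the back side of the neighbouring epoxide carbon, so epoxide migration should not compete.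

**Step 5**
Reactants: 10; 11 acetic acid
Product: 13 4-methoxybenzyl (1S,5S,6R)-5-acetoxy-7-oxabicyclo[4.1.0]hept-2-ene-3-carboxylate (epoxide trans to the acetate), via alkoxytriphenylphosphonium acetate 12 (not isolated)
Conditions: PPh3 (1.5 equiv), DIAD (1.5 equiv), 11 (2 equiv), toluene, 0 °C → rt
Reagents that add atoms: none
Why: Mitsunobu reaction: the hydroxyl is activated as the oxyphosphonium ion 12 and displaced by acetate in an SN2 step, so the acetate is installed and C5 is inverted from R to S in one operation. The epoxide lies on the face of the leaving group and cannot participate, the opposite face of C5 is open, and the alcohol is not allylic, so no SN2′ path exists.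

**Step 6**
Reactants: 13; 14 6-methylheptanoic acid
Product: 15 4-methoxybenzyl (3R,4R,5S)-5-acetoxy-4-hydroxy-3-[(6-methylheptanoyl)oxy]cyclohex-1-ene-1-carboxylate
Conditions: 14 (5 equiv), Cs2CO3 (0.25 equiv), DMF, 45 °C
Reagents that add atoms: none
Why: anti (SN2) opening of a vinyl epoxide by a carboxylate at the allylic carbon, buffered by the free acid: C3 is activated by the adjacent C1=C2 π-system and is open on the face opposite the epoxide, whereas C4 is deactivated inductively and screened on that face by the C5 acetate. Inversion at C3 gives the 3,4-trans relation and frees O4 as the only hydroxyl, so O3 and O4 are distinguished without a protecting group; the excess acid should protonate the alkoxide at once and suppress acyl migration.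

**Step 7**
Reactants: 15; 16 (E)-2-methylbut-2-enoyl chloride (tigloyl chloride)
Product: 17 4-methoxybenzyl (3R,4R,5S)-5-acetoxy-3-[(6-methylheptanoyl)oxy]-4-{[(2E)-2-methylbut-2-enoyl]oxy}cyclohex-1-ene-1-carboxylate
Conditions: 16 (2 equiv), pyridine (5 equiv), DMAP (0.1 equiv), CH2Cl2, 0 °C → rt
Reagents that add atoms: none
Why: nucleophile-catalysed acylation of the single remaining hydroxyl by the acid chloride; the E geometry comes from 16 and is the stable one. Low temperature and a weak base should keep 1,2-acyl migration slower than acylation.

**Step 8**
Reactants: 17
Product: 18 (3R,4R,5S)-5-acetoxy-3-[(6-methylheptanoyl)oxy]-4-{[(2E)-2-methylbut-2-enoyl]oxy}cyclohex-1-ene-1-carboxylic acid (target)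
Conditions: TFA–CH2Cl2 (1:4), anisole (5 equiv), 0 °C
Reagents that add atoms: none
Why: acidolysis of the 4-methoxybenzyl ester through the stabilised benzylic cation, which anisole traps. The three secondary esters and the tiglate double bond should be inert to TFA at 0 °C, and ionisation of the allylic C3–O bond is disfavoured because the cation would sit next to the electron-poor enoic acid.

## Compound list

1 | furan | c1ccoc1 | starting material
2 | 3-acryloyl-1,3-oxazolidin-2-one | C=CC(=O)N1CCOC1=O | starting material
3 | 3-[(1R,2R,4R)-7-oxabicyclo[2.2.1]hept-5-ene-2-carbonyl]-1,3-oxazolidin-2-one (endo) | O=C([C@@H]1C[C@@H]2C=C[C@H]1O2)N1CCOC1=O | intermediate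
4 | 3-[(1R,2R,4S,5S,6R)-3,8-dioxatricyclo[3.2.1.0^{2,4}]octane-6-carbonyl]-1,3-oxazolidin-2-one (exo epoxide) | O=C([C@@H]1C[C@@H]2[C@H]3O[C@H]3[C@H]1O2)N1CCOC1=O | intermediate
5 | 4-methoxybenzyl alcohol | COc1ccc(CO)cc1 | starting material
6 | lithium 4-methoxybenzyl oxide | [Li+].[O-]Cc1ccc(OC)cc1 | intermediate (not isolated)
7 | 4-methoxybenzyl (1R,2R,4S,5S,6R)-3,8-dioxatricyclo[3.2.1.0^{2,4}]octane-6-carboxylate | COc1ccc(COC(=O)[C@@H]2C[C@@H]3[C@H]4O[C@H]4[C@H]2O3)cc1 | intermediate
8 | lithium ester enolate of 7 (C6 deprotonated; enolate geometry not defined) | [Li+].[O-]C(OCc1ccc(OC)cc1)=C1C[C@@H]2[C@H]3O[C@H]3[C@H]1O2 | intermediate (not isolated)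
9 | lithium alkoxide of 10 | [Li+].[O-][C@@H]1CC(C(=O)OCc2ccc(OC)cc2)=C[C@@H]3O[C@H]13 | intermediate (not isolated)
10 | 4-methoxybenzyl (1S,5R,6R)-5-hydroxy-7-oxabicyclo[4.1.0]hept-2-ene-3-carboxylate | O[C@@H]1CC(C(=O)OCc2ccc(OC)cc2)=C[C@@H]3O[C@H]13 | intermediate
11 | acetic acid | CC(=O)O | starting material
12 | alkoxytriphenylphosphonium acetate derived from 10 (configuration of 10 at every centre) | CC(=O)[O-].c1ccccc1[P+](c1ccccc1)(c1ccccc1)O[C@@H]1CC(C(=O)OCc2ccc(OC)cc2)=C[C@@H]3O[C@H]13 | intermediate (not isolated)
13 | 4-methoxybenzyl (1S,5S,6R)-5-acetoxy-7-oxabicyclo[4.1.0]hept-2-ene-3-carboxylate | CC(=O)O[C@H]1CC(C(=O)OCc2ccc(OC)cc2)=C[C@@H]3O[C@H]13 | intermediate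
14 | 6-methylheptanoic acid | CC(C)CCCCC(=O)O | starting material
15 | 4-methoxybenzyl (3R,4R,5S)-5-acetoxy-4-hydroxy-3-[(6-methylheptanoyl)oxy]cyclohex-1-ene-1-carboxylate | O[C@@H]1[C@@H](OC(C)=O)CC(C(=O)OCc2ccc(OC)cc2)=C[C@H]1OC(=O)CCCCC(C)C | intermediate
16 | (E)-2-methylbut-2-enoyl chloride | C/C=C(\C)C(=O)Cl | starting material
17 | 4-methoxybenzyl (3R,4R,5S)-5-acetoxy-3-[(6-methylheptanoyl)oxy]-4-{[(2E)-2-methylbut-2-enoyl]oxy}cyclohex-1-ene-1-carboxylate | C/C=C(\C)C(=O)O[C@@H]1[C@@H](OC(C)=O)CC(C(=O)OCc2ccc(OC)cc2)=C[C@H]1OC(=O)CCCCC(C)C | intermediate
18 | (3R,4R,5S)-5-acetoxy-3-[(6-methylheptanoyl)oxy]-4-{[(2E)-2-methylbut-2-enoyl]oxy}cyclohex-1-ene-1-carboxylic acid | C/C=C(\C)C(=O)O[C@@H]1[C@@H](OC(C)=O)CC(C(=O)O)=C[C@H]1OC(=O)CCCCC(C)C | target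

## Step count and risk

Total step count: 8. Longest linear sequence: 8 steps (1 + 2 → 18); the acyl donors 11, 14 and 16 and the alcohol 5 are bought. Steps 2, 3 and 8 are expected to be routine.

**Step 1 (key step).** The most likely failure is loss of kinetic control. The furan cycloaddition is reversible, and if the Lewis acid stays active while the mixture warms, cycloreversion and re-addition drift the product towards the exo adduct and the racemate. Since the exo adduct of the same dienophile face carries the opposite bridgehead configuration, incomplete endo selectivity erodes the enantiopurity of the future C5 unless the isomers are separated. Fallback (resolution instead of catalysis): it sets out from 1, which adds to acrylic acid without catalyst at room temperature to give, after crystallisation from the exo isomer, the racemic endo-7-oxabicyclo[2.2.1]hept-5-ene-2-carboxylic acid F1. Crystallisation of its salt with the matching enantiomer of 1-phenylethylamine gives the (1R,2R,4R) acid F2. Pivaloyl chloride and Et3N convert F2 into the mixed pivalic anhydride F3, which acylates lithiated oxazolidin-2-one, and the route is rejoined at 3.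

**Step 4.** The most likely failure is competing intramolecular alkylation: the enolate carbon attacks the neighbouring epoxide carbon from the endo face (cyclopropane formation) instead of expelling the bridge oxygen, or excess base isomerises the vinyl epoxide product. Fallback (bridge opening before epoxidation, hydroxyl-directed epoxidation on the monocycle): it sets out from 3, which is transesterified as in step 3 to 4-methoxybenzyl (1R,2R,4R)-7-oxabicyclo[2.2.1]hept-5-ene-2-carboxylate F4. LiN(SiMe3)2 in THF at −78 °C opens the bridge to the dienol 4-methoxybenzyl (5R)-5-hydroxycyclohexa-1,3-diene-1-carboxylate F5, which is kept cold to avoid aromatisation. VO(acac)2 (cat.) with t-BuOOH epoxidises the allylic C3=C4 bond on the face of the hydroxyl, and the route is rejoined at 10.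

**Step 5.** The most likely failure is slow substitution at a carbon next to an epoxide with a weakly acidic partner, which lets elimination of the activated alcohol towards C6, followed by aromatisation, compete. Fallback (stepwise activation and displacement): it sets out from 10, which Tf2O and pyridine at −20 °C convert into the trifluoromethanesulfonate of 10, F6. Tetrabutylammonium acetate in toluene displaces the triflate with inversion, and the route is rejoined at 13.

**Step 6.** The most likely failure is a slow bimolecular opening by a weak nucleophile. This gives time for anchimeric opening by the C5 acetate carbonyl and for acyl migration onto the liberated O4, and both scramble the ester positions. Fallback (oxygen from water, ester by acylation): it sets out from 13, which dilute HClO4 in THF–H2O at 0 °C opens at the allylic carbon to the diol 4-methoxybenzyl (3R,4S,5S)-5-acetoxy-3,4-dihydroxycyclohex-1-ene-1-carboxylate F7 (same spatial arrangement as 15). The less hindered allylic O3–H is then acylated with 14 by carbodiimide coupling (DCC, DMAP cat., CH2Cl2, −20 °C), and the route is rejoined at 15.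

**Step 7.** The most likely failure is slow acylation of a hydroxyl flanked by two acyloxy groups. Under amine base this allows 1,2-acyl migration from O3 or O5 to O4 and deconjugation of the acid chloride through its vinylketene. Fallback (the tiglate double bond is built on the substrate): it sets out from 15, which is esterified with 2-(diethoxyphosphoryl)propanoic acid (DCC, DMAP cat.) to the 4-O-[2-(diethoxyphosphoryl)propanoyl] derivative of 15, F8 (both epimers at the phosphorus-bearing carbon). Horner–Wadsworth–Emmons reaction with acetaldehyde (LiCl, i-Pr2NEt, MeCN, 0 °C) should give the E-alkene, and the route is rejoined at 17.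

## Further compounds

F1 | step 1 | racemic endo-7-oxabicyclo[2.2.1]hept-5-ene-2-carboxylic acid (both enantiomers) | OC(=O)[C@@H]1C[C@@H]2C=C[C@H]1O2.OC(=O)[C@H]1C[C@H]2C=C[C@@H]1O2
F2 | step 1 | (1R,2R,4R)-7-oxabicyclo[2.2.1]hept-5-ene-2-carboxylic acid | OC(=O)[C@@H]1C[C@@H]2C=C[C@H]1O2
F3 | step 1 | mixed anhydride of F2 with pivalic acid | CC(C)(C)C(=O)OC(=O)[C@@H]1C[C@@H]2C=C[C@H]1O2
F4 | step 4 | 4-methoxybenzyl (1R,2R,4R)-7-oxabicyclo[2.2.1]hept-5-ene-2-carboxylate | COc1ccc(COC(=O)[C@@H]2C[C@@H]3C=C[C@H]2O3)cc1
F5 | step 4 | 4-methoxybenzyl (5R)-5-hydroxycyclohexa-1,3-diene-1-carboxylate | O[C@@H]1CC(C(=O)OCc2ccc(OC)cc2)=CC=C1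
F6 | step 5 | trifluoromethanesulfonate of 10 (configuration of 10 at every centre) | FC(F)(F)S(=O)(=O)O[C@@H]1CC(C(=O)OCc2ccc(OC)cc2)=C[C@@H]3O[C@H]13
F7 | step 6 | 4-methoxybenzyl (3R,4S,5S)-5-acetoxy-3,4-dihydroxycyclohex-1-ene-1-carboxylate | O[C@@H]1[C@@H](OC(C)=O)CC(C(=O)OCc2ccc(OC)cc2)=C[C@H]1O
F8 | step 7 | 4-O-[2-(diethoxyphosphoryl)propanoyl] derivative of 15 (both epimers at the phosphorus-bearing carbon) | CCOP(=O)(OCC)C(C)C(=O)O[C@@H]1[C@@H](OC(C)=O)CC(C(=O)OCc2ccc(OC)cc2)=C[C@H]1OC(=O)CCCCC(C)C
A1 | alternative 1 | (−)-shikimic acid, (3R,4S,5R)-3,4,5-trihydroxycyclohex-1-ene-1-carboxylic acid | OC(=O)C1=C[C@@H](O)[C@@H](O)[C@H](O)C1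
A2 | alternative 1 | methyl (1S,5R,6R)-5-hydroxy-7-oxabicyclo[4.1.0]hept-3-ene-3-carboxylate (4,5-epoxide cis to the C3 hydroxyl) | COC(=O)C1=C[C@@H](O)[C@H]2O[C@H]2C1
A3 | alternative 2 | D-arabinose (open-chain form) | O=C[C@@H](O)[C@H](O)[C@H](O)CO
A4 | alternative 2 | ethyl (4S,5R,6R)-4,5,6-trihydroxy-2-methylideneoct-7-enoate | C=C(C(=O)OCC)C[C@H](O)[C@@H](O)[C@H](O)C=C
A5 | alternative 2 | ethyl (3R,4R,5S)-3,4,5-trihydroxycyclohex-1-ene-1-carboxylate | O[C@@H]1[C@@H](O)CC(C(=O)OCC)=C[C@H]1O
A6 | alternative 3 | (1R,6S)-7-oxabicyclo[4.1.0]hept-3-ene (meso) | C1=CC[C@@H]2O[C@@H]2C1
A7 | alternative 3 | (1S,6S)-6-hydroxycyclohex-3-en-1-yl (2E)-2-methylbut-2-enoate | C/C=C(\C)C(=O)O[C@@H]1[C@@H](O)CC=CC1
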